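## Retrosynthetic overview
1. Feature: ring A carries the acyl group at C1, OH at C2, H at C3, OH at C4, prenyl at C5 and H at C6. The prenylated carbon C5 is para to the C2 oxygen. Of the two carbons ortho to that oxygen, C1 is blocked by the acyl group and C3 is wedged between the C2 and C4 oxygens.
2. Key disconnection: the C5–CH2(prenyl) bond is traced back through a Cope and then a Claisen [3,3] shift to the C2 O-prenyl ether of the complete, protected (S)-ketone (Cα OTBS, C4 OMOM).
3. The O-prenyl bond comes from a Mitsunobu reaction of the chelated C2 phenol, which is freed from a bis-MOM ketone by chelation-directed cleavage. The C1–C(=O) bond comes from an aryllithium and a Weinreb amide.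
4. The only stereocentre, Cα (S), is taken from O-methyl-L-tyrosine by diazotisation with net retention and is then only carried through.
5. No ring is formed at any stage. Both benzene rings are bought, so there is no order of ring formation.

Key step: step 8

Remark on the chemistry: the carbinol carbon of the target SMILES is S (OH > C(=O)Ar > CH2Ar > H). This is the spatial arrangement of L-tyrosine, so net retention in the diazotisation gives the required enantiomer.

## Route

Step 1
Reactants: 1 O-methyl-L-tyrosine
Product: 3 (S)-2-hydroxy-3-(4-methoxyphenyl)propanoic acid, via (R)-alpha-lactone 2 (not isolated)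
Conditions: NaNO2 (aq, slow addition), 1 M H2SO4–1,4-dioxane, 0 °C → rt
Reagents that add atoms: water, O
Why: Diazotisation of an α-amino acid with neighbouring-carboxylate participation: the carboxylate expels N2 with inversion to give α-lactone 2 and water opens it at Cα with a second inversion, so the S configuration of 1 is carried into 3 with net retention.

Step 2
Reactants: 3 (S)-2-hydroxy-3-(4-methoxyphenyl)propanoic acid
Product: 4 (S)-2-hydroxy-N-methoxy-3-(4-methoxyphenyl)-N-methylpropanamide
Conditions: MeNHOMe·HCl, EDC·HCl, HOBt, N-methylmorpholine, CH2Cl2, 0 °C → rt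
Reagents that add atoms: N,O-dimethylhydroxylamine hydrochloride, CNOC.Cl
Why: Carbodiimide/HOBt amide coupling (Weinreb amide formation), in which the amine outcompetes the secondary hydroxyl for the active ester and the α-hydroxy acid has no oxazolone pathway by which Cα could racemise.

Step 3
Reactants: 4 (S)-2-hydroxy-N-methoxy-3-(4-methoxyphenyl)-N-methylpropanamide
Product: 5 (S)-2-(tert-butyldimethylsilyloxy)-N-methoxy-3-(4-methoxyphenyl)-N-methylpropanamide
Conditions: TBSCl, imidazole, DMF, rt
Reagents that add atoms: tert-butyldimethylsilyl chloride, CC(C)(C)[Si](C)(C)Cl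
Why: Imidazole-promoted silylation of a secondary alcohol, which masks the only acidic proton before the organolithium step and does not touch Cα.

Step 4
Reactants: 6 4-bromoresorcinol
Product: 7 1-bromo-2,4-bis(methoxymethoxy)benzene
Conditions: MOMCl (2.5 equiv), iPr2NEt, CH2Cl2, 0 °C → rt
Reagents that add atoms: chloromethyl methyl ether, COCCl
Why: Double O-alkylation of the phenols with an α-chloro ether under amine base gives base-stable acetals whose ortho member also stabilises the later aryllithium by coordination.

Step 5
Reactants: 7 1-bromo-2,4-bis(methoxymethoxy)benzene; 5 (S)-TBS-protected Weinreb amide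
Product: 10 (S)-1-[2,4-bis(methoxymethoxy)phenyl]-2-(tert-butyldimethylsilyloxy)-3-(4-methoxyphenyl)propan-1-one, via aryllithium 8 (not isolated), via lithium hemiaminal adduct 9 (not isolated)
Conditions: 7, n-BuLi, THF, −78 °C; then 5, −78 → −40 °C; AcOH/THF quench at −78 °C
Reagents that add atoms: none
Why: Bromine–lithium exchange followed by Weinreb ketone synthesis: the chelated adduct 9 holds until the cold acetic acid quench, which prevents over-addition and keeps the new ketone away from strong base so that Cα stays S.

Step 6
Reactants: 10 (S)-bis-MOM ketone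
Product: 11 (S)-2-(tert-butyldimethylsilyloxy)-1-[2-hydroxy-4-(methoxymethoxy)phenyl]-3-(4-methoxyphenyl)propan-1-one
Conditions: MgBr2·OEt2 (1.2–1.5 equiv), n-BuSH (2.2 equiv), Et2O–CH2Cl2, 0 °C
Reagents that add atoms: none
Why: Chelation-directed Lewis acid/thiol acetal cleavage: Mg(II) bridges the ketone oxygen and the C2 aryl oxygen in a six-membered chelate and so activates only the ortho MOM group, the thiol traps the methoxymethyl cation, and the unassisted C4 MOM ether and the TBS ether react much more slowly under these conditions.

Step 7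
Reactants: 11 (S)-2-hydroxy-4-MOM ketone; 12 3-methylbut-2-en-1-ol (prenyl alcohol)
Product: 13 (S)-2-(tert-butyldimethylsilyloxy)-1-[4-(methoxymethoxy)-2-(3-methylbut-2-enyloxy)phenyl]-3-(4-methoxyphenyl)propan-1-one
Conditions: PPh3, DIAD, THF, 0 °C → rt
Reagents that add atoms: none
Why: Mitsunobu etherification: the hydrogen-bonded C2 phenol is acidic enough to protonate the betaine and attacks the primary allylic oxyphosphonium carbon in an SN2 manner, and the neutral medium avoids the enolisation of the α-silyloxy ketone that carbonate-mediated alkylation would risk.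

Step 8
Reactants: 13 (S)-C2 O-prenyl ether (Cα OTBS, C4 OMOM)
Product: 16 (S)-2-(tert-butyldimethylsilyloxy)-1-[2-hydroxy-4-(methoxymethoxy)-5-(3-methylbut-2-enyl)phenyl]-3-(4-methoxyphenyl)propan-1-one, via C3 reverse-prenyl ortho-dienone 14 (not isolated), via C5 prenyl para-dienone 15 (not isolated)
Conditions: Eu(fod)3 (10 mol %), PhMe, 80 °C, Ar
Reagents that add atoms: none
Why: Eu(III) binds the ketone oxygen and the C2 ether oxygen as a six-membered chelate and polarises the O–CH2 bond, so the aromatic Claisen [3,3] shift can run well below purely thermal temperatures, and the dimethyl-substituted allyl terminus bonds to C3, the only ortho carbon that bears hydrogen, to give the linearly conjugated dienone 14 with a 1,1-dimethylallyl group. In 14 the quaternary allylic carbon is squeezed between the C2 carbonyl and the C4 OMOM group, so the Cope [3,3] shift across C3–C4=C5 (CH2 terminus to C5) should outrun enolisation at C3; it gives the cross-conjugated dienone 15, the double allyl inversion restores a linear prenyl group, and tautomerisation to the hydrogen-bonded o-hydroxyaryl ketone 16 makes the sequence irreversible. The closest known reaction type is the thermal or lanthanide-catalysed para-Claisen (Claisen–Cope) rearrangement of prenyl ethers of o-acylphenols, such as 2-prenyloxyacetophenones, the derived chalcones and 5-O-prenylflavanones. No ring is closed and no lasting stereocentre is made, because the sp3 centres at C3 of 14 and C5 of 15 vanish on aromatisation. The selectivity needed is para (C5) over ortho (C3) delivery, and it rests on the acyl block at C1, on the crowding at C3, and on the fact that even a dienone formed by ipso attack at C1 could only relay the allyl group to the same C5. The medium holds neither Brønsted acid nor base, so the Cα silyloxy ketone stereocentre, the MOM acetal and the TBS ether should pass unchanged.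

Step 9
Reactants: 16 (S)-Cα O-TBS, C4 O-MOM ether of the target
Product: 17 (S)-2-(tert-butyldimethylsilyloxy)-1-[2,4-dihydroxy-5-(3-methylbut-2-enyl)phenyl]-3-(4-methoxyphenyl)propan-1-one
Conditions: ZnBr2 (2 equiv), n-PrSH (3 equiv), CH2Cl2, 0 °C, short contact time
Reagents that add atoms: none
Why: Lewis acid/thiol transacetalisation of the aryl MOM ether, a fast aprotic cleavage that spares the prenyl alkene from strong Brønsted acid and the ketone from long acid contact, and any concurrent loss of the TBS group would only anticipate step 10.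

Step 10
Reactants: 17 (S)-Cα O-TBS ether of the target
Product: 18 lespeflorin C2, (S)-1-[2,4-dihydroxy-5-(3-methylbut-2-enyl)phenyl]-2-hydroxy-3-(4-methoxyphenyl)propan-1-one
Conditions: HF·pyridine, pyridine–THF, 0 °C → rt; pH 7 phosphate buffer quench
Reagents that add atoms: none
Why: Fluoride-driven desilylation under pyridine-buffered, weakly acidic conditions, which avoids the basic medium in which an α-hydroxy ketone could enolise, so the S carbinol is released unchanged.

## Compound list
1 | O-methyl-L-tyrosine, (S)-2-amino-3-(4-methoxyphenyl)propanoic acid | COc1ccc(C[C@H](N)C(=O)O)cc1 | starting material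
2 | (R)-3-(4-methoxybenzyl)oxiran-2-one (α-lactone) | COc1ccc(C[C@H]2OC2=O)cc1 | intermediate (not isolated)
3 | (S)-2-hydroxy-3-(4-methoxyphenyl)propanoic acid | COc1ccc(C[C@H](O)C(=O)O)cc1 | intermediate
4 | (S)-2-hydroxy-N-methoxy-3-(4-methoxyphenyl)-N-methylpropanamide | COc1ccc(C[C@H](O)C(=O)N(C)OC)cc1 | intermediate
5 | (S)-2-(tert-butyldimethylsilyloxy)-N-methoxy-3-(4-methoxyphenyl)-N-methylpropanamide | COc1ccc(C[C@H](O[Si](C)(C)C(C)(C)C)C(=O)N(C)OC)cc1 | intermediate
6 | 4-bromoresorcinol | Oc1ccc(Br)c(O)c1 | starting material
7 | 1-bromo-2,4-bis(methoxymethoxy)benzene | COCOc1ccc(Br)c(OCOC)c1 | intermediate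
8 | 2,4-bis(methoxymethoxy)phenyllithium | [Li]c1ccc(OCOC)cc1OCOC | intermediate (not isolated)
9 | lithium alkoxide of the tetrahedral adduct of 8 with 5 (Cα S, hemiaminal carbon undefined) | COc1ccc(C[C@H](O[Si](C)(C)C(C)(C)C)C(O[Li])(N(C)OC)c2ccc(OCOC)cc2OCOC)cc1 | intermediate (not isolated)
10 | (S)-1-[2,4-bis(methoxymethoxy)phenyl]-2-(tert-butyldimethylsilyloxy)-3-(4-methoxyphenyl)propan-1-one | COc1ccc(C[C@H](O[Si](C)(C)C(C)(C)C)C(=O)c2ccc(OCOC)cc2OCOC)cc1 | intermediate
11 | (S)-2-(tert-butyldimethylsilyloxy)-1-[2-hydroxy-4-(methoxymethoxy)phenyl]-3-(4-methoxyphenyl)propan-1-one | COc1ccc(C[C@H](O[Si](C)(C)C(C)(C)C)C(=O)c2ccc(OCOC)cc2O)cc1 | intermediate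
12 | 3-methylbut-2-en-1-ol (prenyl alcohol) | CC(C)=CCO | starting material
13 | (S)-2-(tert-butyldimethylsilyloxy)-1-[4-(methoxymethoxy)-2-(3-methylbut-2-enyloxy)phenyl]-3-(4-methoxyphenyl)propan-1-one (key-step precursor) | COc1ccc(C[C@H](O[Si](C)(C)C(C)(C)C)C(=O)c2ccc(OCOC)cc2OCC=C(C)C)cc1 | intermediate
14 | ortho-dienone: ring A as cyclohexa-2,4-dienone with C2=O, sp3 C3 bearing H and 2-methylbut-3-en-2-yl, C4 OMOM, C1 acyl (Cα S, C3 undefined) | COc1ccc(C[C@H](O[Si](C)(C)C(C)(C)C)C(=O)C2=CC=C(OCOC)C(C(C)(C)C=C)C2=O)cc1 | intermediate (not isolated)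
15 | para-dienone: ring A as cyclohexa-2,5-dienone with C2=O, sp3 C5 bearing H and 3-methylbut-2-enyl, C4 OMOM, C1 acyl (Cα S, C5 undefined) | COc1ccc(C[C@H](O[Si](C)(C)C(C)(C)C)C(=O)C2=CC(CC=C(C)C)C(OCOC)=CC2=O)cc1 | intermediate (not isolated)
16 | (S)-2-(tert-butyldimethylsilyloxy)-1-[2-hydroxy-4-(methoxymethoxy)-5-(3-methylbut-2-enyl)phenyl]-3-(4-methoxyphenyl)propan-1-one (key-step product) | COc1ccc(C[C@H](O[Si](C)(C)C(C)(C)C)C(=O)c2cc(CC=C(C)C)c(OCOC)cc2O)cc1 | intermediate
17 | (S)-2-(tert-butyldimethylsilyloxy)-1-[2,4-dihydroxy-5-(3-methylbut-2-enyl)phenyl]-3-(4-methoxyphenyl)propan-1-one | COc1ccc(C[C@H](O[Si](C)(C)C(C)(C)C)C(=O)c2cc(CC=C(C)C)c(O)cc2O)cc1 | intermediate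
18 | lespeflorin C2, (S)-1-[2,4-dihydroxy-5-(3-methylbut-2-enyl)phenyl]-2-hydroxy-3-(4-methoxyphenyl)propan-1-one | COc1ccc(C[C@H](O)C(=O)c2cc(CC=C(C)C)c(O)cc2O)cc1 | target

## Count and risks
Total step count: 10. Longest linear sequence: 9 (steps 1–3 and 5–10). Step 4 is the side branch.

**Step 8 (Claisen–Cope relay).**
- What may go wrong: the ortho-dienone may enolise before the Cope shift, so that the allyl group stays at C3 in its inverted form. The allyl–oxygen bond may ionise with loss of the prenyl group. Long heating may slowly erode the configuration at Cα.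
- Fallback: it sets out from 11 and comes back at 16, and it replaces the sigmatropic relay by halogenation and cross-coupling.
  - Electrophilic iodination of 11 with NIS in MeCN at 0 °C → rt should go to C5, which is para to the free C2 phenol and less hindered than C3. This gives the 5-iodo ketone F1.
  - A Stille coupling of F1 with tributyl(3-methylbut-2-enyl)stannane (Pd(PPh3)4, DMF, 80 °C, neutral medium) then forms the C5–CH2 bond and delivers 16.

**Step 6 (selective ortho MOM cleavage).**
- What may go wrong: discrimination between the two acetals may be lost (over-cleavage at C4), or part of the silyl group may be lost.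
- Fallback: it sets out from 10 and comes back at 11, and it gives up selective cleavage in favour of exhaustive cleavage and selective re-protection.
  - Both MOM groups are removed on purpose with excess ZnBr2/n-PrSH in CH2Cl2 (0 °C → rt) to give the resorcinol ketone F2.
  - MOMCl (1.05 equiv) and iPr2NEt in CH2Cl2 at 0 °C then alkylate only the C4 hydroxyl, because the C2 hydroxyl is tied up in the hydrogen bond to the ketone. This gives 11.

**Step 9 (MOM removal next to the prenyl group).**
- What may go wrong: the freed C4 phenol may cyclise onto the neighbouring prenyl alkene under acid. The thiol may add to that alkene. The ketone may enolise under acid and lose enantiopurity.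
- Fallback: it sets out from 11 and comes back at 18, and it changes the C4 protecting group before the alkene is present, so that the endgame needs only fluoride.
  - The remaining MOM group of 11 is cleaved with ZnBr2/n-PrSH to the resorcinol ketone F2.
  - TBSCl and imidazole in CH2Cl2 at 0 °C silylate the unchelated C4 hydroxyl to give the bis-TBS phenol F3, and they would also restore any Cα silyl group lost on the way.
  - A Mitsunobu reaction with 12 (PPh3, DIAD, THF) gives the C2 O-prenyl ether F4.
  - The same Eu(fod)3-catalysed Claisen–Cope relay, helped by the bulkier C4 silyloxy group, gives the 5-prenyl bis-TBS ether F5.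
  - HF·pyridine in pyridine–THF removes both silyl groups in one operation to give 18.

## Further compounds
F1 | step 8 | (S)-2-(tert-butyldimethylsilyloxy)-1-[2-hydroxy-5-iodo-4-(methoxymethoxy)phenyl]-3-(4-methoxyphenyl)propan-1-one | COc1ccc(C[C@H](O[Si](C)(C)C(C)(C)C)C(=O)c2cc(I)c(OCOC)cc2O)cc1
F2 | step 6 | (S)-2-(tert-butyldimethylsilyloxy)-1-(2,4-dihydroxyphenyl)-3-(4-methoxyphenyl)propan-1-one | COc1ccc(C[C@H](O[Si](C)(C)C(C)(C)C)C(=O)c2ccc(O)cc2O)cc1
F3 | step 9 | (S)-2-(tert-butyldimethylsilyloxy)-1-[4-(tert-butyldimethylsilyloxy)-2-hydroxyphenyl]-3-(4-methoxyphenyl)propan-1-one | COc1ccc(C[C@H](O[Si](C)(C)C(C)(C)C)C(=O)c2ccc(O[Si](C)(C)C(C)(C)C)cc2O)cc1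
F4 | step 9 | (S)-2-(tert-butyldimethylsilyloxy)-1-[4-(tert-butyldimethylsilyloxy)-2-(3-methylbut-2-enyloxy)phenyl]-3-(4-methoxyphenyl)propan-1-one | COc1ccc(C[C@H](O[Si](C)(C)C(C)(C)C)C(=O)c2ccc(O[Si](C)(C)C(C)(C)C)cc2OCC=C(C)C)cc1
F5 | step 9 | (S)-2-(tert-butyldimethylsilyloxy)-1-[4-(tert-butyldimethylsilyloxy)-2-hydroxy-5-(3-methylbut-2-enyl)phenyl]-3-(4-methoxyphenyl)propan-1-one | COc1ccc(C[C@H](O[Si](C)(C)C(C)(C)C)C(=O)c2cc(CC=C(C)C)c(O[Si](C)(C)C(C)(C)C)cc2O)cc1
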